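## Structural features

The target is a germacranolide: a ten-membered carbocycle C1–C10 (germacrane numbering; C14 on C10, C15 on C4) fused along C6–C7 to a γ-alkylidene butenolide (O–C6, C7=C11, C12=O, C13 on C11), whose exocyclic C5=C6 bond lies inside the carbocycle. Six of the ten ring carbons are sp2 or epoxide carbons: the (Z)-C1=C10 trisubstituted alkene, the cis C2–C3 epoxide, the ring-cis C5=C6 enol ester and C7. The stereocentres form two sets that cannot relay to each other: C2/C3/C4 (epoxide syn to the tertiary C4–OH) and the trans-dioxygenated pair C8/C9, separated by sp2 carbons on both sides. Four different allylic acyloxy groups must be placed: angelate on O8, acetates on O9 and O13, and (E)-4-hydroxy-3-methylbut-2-enoate on O14, next to a free tertiary and a free primary hydroxyl. Fragile groups are the dienol lactone (an acylating agent, labile to base and nucleophiles), the vinyl epoxide beside a tertiary carbinol (acid-labile), the angelate (Z to E isomerisation) and the vicinal C8/C9 esters (acyl migration). The real difficulty is the strained ten-membered ring with its (Z)-C1=C10 bond and ketone-level C6, together with control of C4 relative to C8/C9. The key step exploits the array O–C6···C1–C10–C9–O: C6 (carbonyl level) and C10 (alkene carbon whose neighbour C9 bears oxygen) both flank C1, so the ring is the Grob fragmentation product of a cis-decalin with ring A = C1–C6 and ring B = C6–C7–C8–C9–C10–C1, cut at the C1–C6 fusion bond. The same ten carbons plus C15 map onto isoprene (C2–C5, C15) and a benzoquinone (C6–C10, C1).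

## Logic of the disconnections

40 ⇐ 39 ⇐ 36 + 37 and 36 ⇐ 31 + 35. Cut: the O–Si bond of the side chain and the acyl C–O bonds at O8 and O14. These esters cannot survive the basic ring expansion and are therefore last. This removes both unsaturated acyl groups. Demand: the primary C14–OH must be acylated before the hindered secondary C8–OH, and the angelate must be introduced without Z to E isomerisation or acetyl migration from O9.

31 ⇐ 30 ⇐ 29. Cut: the two 4-methoxybenzyl C–O bonds and the two C–O bonds of the 2,3-epoxide. The epoxide is syn to the C4 hydroxyl, so it is the product of a hydroxyl-directed oxygen transfer to a 1(10),2-diene. Demand: reaction at C2=C3 only, not at C1=C10 or the enol-ester C5=C6.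

29 ⇐ 28 ⇐ 27 ⇐ 26. Cut: the acetyl C–O bonds at O13 and O9, the silyl ethers, and the enol-lactone bond C12–O(C6) with the C5=C6 π bond. This returns to a hydroxybutenolide, the ring tautomer of a (Z)-4-oxo-2-enoic acid. Demand: enolisation of the C6 ketone can only go toward C5 (C7 carries no hydrogen), and must give the ring-cis C5=C6 geometry.

26 ⇐ 24 (key). Reconnect C1–C6; remove the C1=C10 π bond and the C6 carbonyl; restore the C9–C10 epoxide and the C6–O lactone bond. The strained ten-membered ring becomes a cis-decalin whose faces are rigid, and the (Z)-alkene becomes a stereochemical consequence of an antiperiplanar fragmentation. Demand: O10 cis to C2 on ring B, a cis ring fusion, a C6 alkoxide that is released only in this step, and protected O8 and O4.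

24 ⇐ 23 ⇐ 22 ⇐ 20 + 21, and 20 ⇐ 19. Cut: C7=C11 (dehydration), C7–C11 (intramolecular aldol), the ester bond O6–C12, and the C6–O bond (enolate oxidation). All three lactone carbons come from one commercial acid. Demand: enolisation of the C7 ketone toward C6, not toward the oxygenated C8.

19 ⇐ 18 ⇐ 15 ⇐ 14. Cut: the silyl ether at O4, the O8–benzyl bond, the C9–O10 bond (epoxide migration in reverse), and the C8–C9 epoxide back to an enone. One enone and the tertiary O10 supply both oxygens of the trans C8/C9 pair and leave them differentiated. Demand: epoxidation anti to O10, so that O10 can open the epoxide at C9 from the rear.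

14 ⇐ 13 ⇐ 10 ⇐ 9. Cut: the ketal, then C4–OH/C2=C3 back to a C3–C4 epoxide, then to the ring A alkene. C4 is set on the convex face of the cis-decalin. Demand: convex-face epoxidation, opening at C3, and elimination toward C2 only.

9 ⇐ 3 + 6, and 6 ⇐ 4 + 5. Cut: C10–C14 and the O–Si bond. Addition to the C10 ketone from the convex face fixes O10 on the face of C2, as the fragmentation requires. Demand: 1,2-addition without enolisation at C1.

3 ⇐ 1 + 2. Cut: C1–C2 and C5–C6 (Diels–Alder). All ten ring carbons and C15 arrive in one step. Demand: discrimination of the two enantiotopic faces of each enone double bond of 1, and "para" orientation so that C15 sits on C4.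

35 ⇐ 34 ⇐ 33 ⇐ 32. Cut: the ester O–C, O–Si and C4–H bonds of the side chain, which comes from a commercial (E)-aldehyde ester.

## Other disconnections considered

Alternative 1: the first that comes to mind. Cut C9–C10 and close the ring by a Nozaki–Hiyama–Kishi reaction (CrCl2, NiCl2 cat.) of the (Z)-alkenyl iodide and the C9 aldehyde in seco-compound A1. The chain would have to fold with three cis-configured units (iodoalkene, epoxide, dienol lactone) already in place, so strain and entropy both oppose closure and intermolecular coupling competes. The new C9 carbinol would be set under Felkin control from C8, which predicts the 8,9-anti (erythro) relationship and not the threo one required. Each of the five stereocentres of A1 needs its own reagent-controlled step in open-chain fragments. The chosen plan sets C4, C8 and C9 on the faces of a decalin made in one step and obtains the ring by a fragmentation driven by C=O formation and epoxide strain release.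

Alternative 2: cut C8–C9 and form it by an anionic oxy-Cope rearrangement (KH, 18-crown-6) of the 1,2-dialkenylcyclohexenol A2, both termini carrying oxygen. The chair transition state places the ring bond C1–C2 equatorial and so leads to the (E)-C1=C10 alkene; the (Z)-isomer needs the axial arrangement. The configuration at C8/C9 would depend on the chair/boat partition and on two enol ether geometries. The rearrangement gives the C6 enolate toward C7, so C7=C11 and C5=C6 would still need two oxidation-level adjustments. The ketone from which A2 is made is a β,γ-unsaturated β-oxygenated cyclohexanone that aromatises easily.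

Alternative 3: cut C5–C6 and close it by an intramolecular vinylogous Mukaiyama aldol addition of the 2-silyloxyfuran in A3 to the C5 aldehyde, then dehydrate to the enol lactone. This closure sets no stereocentre, has no driving force to offset ring strain, and needs a Lewis acid next to a vinyl epoxide and a neopentyl α-oxygenated aldehyde. A3 itself requires separate control of C2, C3, C4, C8, C9 and of the (Z)-alkene, which is a longer assembly than the one-step cycloaddition of the chosen plan.

Key step: step 14

Remarks on the chemistry. Germacrane numbering is used for every intermediate; in the bicyclic compounds α is the face carrying H-1 (and H-6 or O-6) and β the opposite face. The (R)-BINOL ligand of step 1 is assumed to favour the (4aS,8aR) adduct drawn; the mirror-image ligand is to be taken if the sense of induction is the opposite.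

## Steps

Step 1
Reactants: 1 4,4-dimethoxycyclohexa-2,5-dien-1-one; 2 isoprene
Product: 3 (4aS,8aR)-4,4-dimethoxy-6-methyl-4a,5,8,8a-tetrahydronaphthalen-1(4H)-one (cis-fused; C10 ketone, C8=C9, C7 ketal, C3=C4 bearing C15)
Conditions: (R)-BINOL, TiCl2(OiPr)2 (10 mol %), 4 Å MS, CH2Cl2, −20 °C → rt
Reagents that add atoms: none
Why: Catalytic enantioselective Diels–Alder reaction of a quinone monoketal; suprafacial addition gives the cis fusion, the "para" orientation places C15 on C4, and the chiral Lewis acid selects one enantiotopic face of an enone double bond, which sets C1 and C6.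

Step 2
Reactants: 4 (tributylstannyl)methanol; 5 4-methoxybenzyl chloride
Product: 6 tributyl[(4-methoxybenzyloxy)methyl]stannane
Conditions: NaH, n-Bu4NI (cat.), THF/DMF, 0 °C → rt
Reagents that add atoms: none
Why: Williamson etherification of a primary alkoxide with a benzylic chloride.

Step 3
Reactants: 3 cis-fused adduct; 6 stannane
Product: 9 10β-triethylsilyloxy-10α-[(4-methoxybenzyloxy)methyl] derivative of 3 (C7 ketal, C8=C9, C3=C4), via (4-methoxybenzyloxy)methyllithium 7 (not isolated), via tertiary alcohol 8 (not isolated)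
Conditions: 6, n-BuLi, THF, −78 °C; CeCl3; 3, −78 °C; aq. NH4Cl; then Et3SiCl, imidazole, DMAP, DMF, 40 °C
Reagents that add atoms: chlorotriethylsilane, CC[Si](Cl)(CC)CC
Why: Tin–lithium exchange gives the α-alkoxymethyl anion, whose cerium reagent should add 1,2 to the enone without enolising C1. Attack from the convex α face puts C14 α and O10 β, that is cis to C2. The silyl ether later blocks the β face.

Step 4
Reactants: 9 silyl ether
Product: 10 3α,4α-epoxide of 9
Conditions: mCPBA (1.1 equiv), NaHCO3, CH2Cl2, 0 °C
Reagents that add atoms: 3-chloroperoxybenzoic acid, OOC(=O)c1cccc(Cl)c1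
Why: Peracid epoxidation of the electron-rich trisubstituted ring A alkene from the convex α face sets C4; the C8=C9 bond, flanked by two fully substituted carbons and deactivated by allylic oxygens, should not react.

Step 5
Reactants: 10 epoxide
Product: 13 4α-hydroxy-2-ene (tertiary allylic alcohol, C15 β; ketal and C8=C9 retained), via hydroxy selenide 11 (not isolated), via selenoxide 12 (not isolated)
Conditions: (PhSe)2, NaBH4, EtOH, 75 °C; then H2O2, THF, 0 °C → rt
Reagents that add atoms: none
Why: The selenolate opens the epoxide trans-diaxially at the less substituted C3, and selenoxide syn-elimination can only go toward C2 because C4 has no hydrogen. The C4 configuration is retained.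

Step 6
Reactants: 13 allylic alcohol
Product: 14 enone (C7 ketone conjugated with C8=C9; 10β-OSiEt3, 4α-OH)
Conditions: PPTS, acetone/H2O (10:1), rt
Reagents that add atoms: water, O
Why: Hydrolysis of an allylic dimethyl ketal to the conjugated enone under conditions that the tertiary silyl ether and tertiary allylic alcohol should tolerate.

Step 7
Reactants: 14 enone
Product: 15 8α,9α-epoxy ketone
Conditions: TBHP, DBU, CH2Cl2, 0 °C → rt
Reagents that add atoms: tert-butyl hydroperoxide, CC(C)(C)OO
Why: Weitz–Scheffer (nucleophilic) epoxidation; the hydroperoxide adds to C9 anti to the 10β-silyloxy group on the convex face, which sets C8 and fixes the epoxide trans to O10; the ring A alkene is inert.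

Step 8
Reactants: 15 epoxy ketone
Product: 18 9β,10β-epoxy-8α-(4-methoxybenzyloxy) C7 ketone with free 4α-OH, via desilylated epoxy alcohol 16 (not isolated), via rearranged hydroxy ketone 17 (not isolated)
Conditions: TBAF, THF, 0 °C; then 4-methoxybenzyl bromide, 0 °C → rt
Reagents that add atoms: 4-methoxybenzyl bromide, COc1ccc(CBr)cc1
Why: Payne rearrangement: the liberated 10β-alkoxide opens the trans-disposed epoxide at C9 with inversion, giving the more substituted 9β,10β-epoxide and the less basic α-keto C8 alkoxide, which is trapped by benzylation. This sets C9 trans to O8 and differentiates the two oxygens.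

Step 9
Reactants: 18 tertiary alcohol
Product: 19 4-O-tert-butyldimethylsilyl ether of 18
Conditions: TBSOTf, 2,6-lutidine, CH2Cl2, −78 → 0 °C
Reagents that add atoms: tert-butyldimethylsilyl trifluoromethanesulfonate, CC(C)(C)[Si](C)(C)OS(=O)(=O)C(F)(F)F
Why: Silylation of the tertiary allylic hydroxyl with a silyl triflate; the ketone and hindered epoxide should survive at low temperature.

Step 10
Reactants: 19 ketone
Product: 20 6α-hydroxy ketone (cis-fused α-ketol)
Conditions: LiN(SiMe3)2, THF, −78 °C; 2-(phenylsulfonyl)-3-phenyloxaziridine, −78 °C; AcOH, −78 °C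
Reagents that add atoms: 2-(phenylsulfonyl)-3-phenyloxaziridine, O=S(=O)(c1ccccc1)N1OC1c1ccccc1
Why: Enolate hydroxylation; kinetic deprotonation should occur at C6 because the α-alkoxy C8–H is kinetically less acidic and shielded, and oxygen transfer from the convex α face keeps the cis fusion. The cold acidic quench prevents premature fragmentation of the new alkoxide.

Step 11
Reactants: 20 α-ketol; 21 3-(tert-butyldimethylsilyloxy)propanoic acid
Product: 22 6-O-[3-(tert-butyldimethylsilyloxy)propanoyl] ester of 20
Conditions: EDC·HCl, DMAP, CH2Cl2, rt → 35 °C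
Reagents that add atoms: none
Why: Steglich-type esterification of the activated tertiary α-ketol hydroxyl; the only other oxygens are protected.

Step 12
Reactants: 22 ester
Product: 23 aldol lactone (7-hydroxy-12,6-olide with C13 silyloxymethyl on C11; mixture at C7 and C11)
Conditions: LiN(SiMe3)2, THF, −78 °C; AcOH, −78 °C
Reagents that add atoms: none
Why: Intramolecular aldol addition (5-exo) of the kinetically formed ester enolate to the adjacent C7 ketone; the two new centres are removed in step 13.

Step 13
Reactants: 23 aldol lactone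
Product: 24 tricyclic butenolide (7(11)-en-12,6-olide fused to the cis-decalin; 9β,10β-epoxide, 8α-OPMB, 4α-OTBS)
Conditions: Ph2S[OC(CF3)2Ph]2, CH2Cl2, 0 °C → rt
Reagents that add atoms: none
Why: Sulfurane dehydration of the tertiary β-hydroxy lactone toward the acidic C11–H gives the conjugated tetrasubstituted butenolide.

Step 14
Reactants: 24 tricyclic butenolide
Product: 26 ten-membered hydroxybutenolide (6-hydroxy-12,6-olide, (1(10)Z,2Z)-diene, free 9-OH; both C6 epimers), via potassium hydroxy carboxylate 25 (not isolated)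
Conditions: KOH, THF/H2O (3:1), 50 °C; then aq. H3PO4/KH2PO4 to pH 4, 0 °C
Reagents that add atoms: potassium hydroxide, [K+].[OH-]
Why: Hydroxide opens the lactone to the (Z)-carboxylate 25 and frees the tertiary C6 alkoxide, whose lone pair pushes into the C6–C1 bond: C6=O forms, C1–C6 breaks, the C1=C10 π bond forms and the C10–O bond of the epoxide breaks to leave the C9 alkoxide. The closest known reaction type is the Grob (Wharton) fragmentation of γ-oxygenated alkoxides, including the epoxy-alcohol variant used to make medium-ring ketones. No ring is closed in the fragmentation: the ten-membered ring is released by scission of the zero bridge of the bicyclo[4.4.0]decane, and on acidification the (Z)-4-oxo-2-enoic acid recloses to the hydroxybutenolide by 5-exo-trig addition of the carboxyl oxygen to the C6 ketone. No stereocentre is created; C4, C8 and C9 are carried through, and the C6 hemiketal centre is lost in step 15. The (Z)-geometry of C1=C10 follows from the antiperiplanar requirement: O10 is cis to C2 on ring B, so when the C10–O bond is anti to C1–C6 the C1–C2 bond is axial and gauche to C9, and C2 and C9 end cis; the trans-fused or O10-epimeric arrangement could not fragment this way. The step needs fragmentation to win over plain epoxide opening and over vinylogous deprotonation at C8. This is secured because the donor is generated only by saponification, the trisubstituted epoxide is hindered toward external hydroxide, O8 and O4 are protected, and the carboxylate formed first no longer acidifies C8–H. The developing C1=C10 bond is conjugated with C2=C3 and the epoxide strain is released, which should drive the cleavage.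

Step 15
Reactants: 26 hydroxybutenolide
Product: 27 dienol lactone 9-acetate (C5=C6 enol lactone, 9-OAc, 8-OPMB, 14-OPMB, 13-OTBS, 4-OTBS)
Conditions: Ac2O, Et3N, DMAP (cat.), CH2Cl2, 0 → 35 °C
Reagents that add atoms: acetic anhydride, CC(=O)OC(C)=O
Why: Enol lactonisation of a γ-keto acid: under base the pseudo-acid opens, the carboxylate forms a mixed anhydride, and the C6 ketone can enolise only toward C5, so O-acylation gives the γ-alkylidene butenolide. The ring should favour C4 cis to C7, and the C9 hydroxyl is acetylated in the same operation.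

Step 16
Reactants: 27 bis-silyl ether
Product: 28 4,13-diol
Conditions: HF·pyridine, pyridine, THF, 0 °C → rt
Reagents that add atoms: none
Why: Buffered fluoride desilylation of the primary and tertiary silyl ethers; benzyl ethers, acetate and enol lactone should survive.

Step 17
Reactants: 28 diol
Product: 29 13-acetate
Conditions: AcCl, 2,4,6-collidine, CH2Cl2, −78 °C
Reagents that add atoms: acetyl chloride, CC(Cl)=O
Why: Selective acetylation of the primary allylic hydroxyl; the tertiary C4–OH does not react under these conditions.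

Step 18
Reactants: 29 dienol
Product: 30 2,3-epoxide syn to the C4 hydroxyl
Conditions: VO(acac)2 (cat.), TBHP, CH2Cl2, 0 °C
Reagents that add atoms: tert-butyl hydroperoxide, CC(C)(C)OO
Why: Hydroxyl-directed vanadium-catalysed epoxidation delivers oxygen to the allylic C2=C3 bond on the face of the C4 hydroxyl, which sets C2 and C3. The enol-ester C5=C6 is electron-poor and C1=C10 is not allylic to the hydroxyl.

Step 19
Reactants: 30 bis(4-methoxybenzyl) ether
Product: 31 8,14-diol
Conditions: DDQ, CH2Cl2/pH 7 phosphate buffer, 0 °C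
Reagents that add atoms: none
Why: Oxidative cleavage of both 4-methoxybenzyl ethers under neutral buffered conditions that the vinyl epoxide and esters should tolerate.

Step 20
Reactants: 32 ethyl (E)-3-methyl-4-oxobut-2-enoate
Product: 33 ethyl (E)-4-hydroxy-3-methylbut-2-enoate
Conditions: NaBH4, CeCl3·7H2O, EtOH, −20 °C
Reagents that add atoms: none
Why: Luche 1,2-reduction of the enal; the ester and the alkene geometry are untouched.

Step 21
Reactants: 33 allylic alcohol
Product: 34 ethyl (E)-4-(tert-butyldimethylsilyloxy)-3-methylbut-2-enoate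
Conditions: TBSCl, imidazole, DMF, rt
Reagents that add atoms: tert-butyldimethylsilyl chloride, CC(C)(C)[Si](C)(C)Cl
Why: Standard silylation of a primary alcohol.

Step 22
Reactants: 34 ester
Product: 35 (E)-4-(tert-butyldimethylsilyloxy)-3-methylbut-2-enoic acid
Conditions: LiOH, THF/H2O, 0 °C → rt; aq. NaH2PO4
Reagents that add atoms: lithium hydroxide, [Li+].[OH-]
Why: Saponification; the (E)-geometry prevents lactonisation and the silyl ether survives mild base and the buffered work-up.

Step 23
Reactants: 31 diol; 35 acid
Product: 36 14-O-[(E)-4-(tert-butyldimethylsilyloxy)-3-methylbut-2-enoyl] ester with free 8-OH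
Conditions: EDC·HCl, DMAP (cat.), CH2Cl2, −20 °C
Reagents that add atoms: none
Why: Carbodiimide esterification of the primary allylic C14 hydroxyl in preference to the hindered secondary C8 and tertiary C4 hydroxyls; the low temperature limits acetyl migration from O9.

Step 24
Reactants: 36 alcohol; 37 angelic acid
Product: 39 8-O-angeloyl derivative (silyl-protected target), via mixed anhydride 38 (not isolated)
Conditions: 37, 2,4,6-Cl3C6H2COCl, Et3N, toluene, rt; then 36, 75 °C
Reagents that add atoms: none
Why: Yamaguchi esterification through the mixed anhydride without a nucleophilic catalyst, which should acylate the secondary hydroxyl while avoiding angelate to tiglate isomerisation.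

Step 25
Reactants: 39 silyl ether
Product: 40 CNP0290534.1 (target)
Conditions: HF·pyridine, pyridine, THF, 0 °C
Reagents that add atoms: none
Why: Buffered fluoride cleavage of the primary allylic silyl ether; all esters, the epoxide and the enol lactone should be stable.

## Compound list

1 | 4,4-dimethoxycyclohexa-2,5-dien-1-one | COC1(OC)C=CC(=O)C=C1 | starting material
2 | isoprene | C=CC(C)=C | starting material
3 | (4aS,8aR)-4,4-dimethoxy-6-methyl-4a,5,8,8a-tetrahydronaphthalen-1(4H)-one | O=C1C=CC(OC)(OC)[C@H]2CC(C)=CC[C@@H]12 | intermediate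
4 | (tributylstannyl)methanol | CCCC[Sn](CCCC)(CCCC)CO | starting material
5 | 4-methoxybenzyl chloride | COc1ccc(CCl)cc1 | starting material
6 | tributyl[(4-methoxybenzyloxy)methyl]stannane | CCCC[Sn](CCCC)(CCCC)COCc1ccc(OC)cc1 | intermediate
7 | (4-methoxybenzyloxy)methyllithium | [Li]COCc1ccc(OC)cc1 | intermediate
8 | 10β-hydroxy-10α-[(4-methoxybenzyloxy)methyl] adduct (tertiary alcohol) | O[C@@]1(COCc2ccc(OC)cc2)C=CC(OC)(OC)[C@H]3CC(C)=CC[C@@H]13 | intermediate
9 | 10β-triethylsilyl ether of 8 | CC[Si](CC)(CC)O[C@@]1(COCc2ccc(OC)cc2)C=CC(OC)(OC)[C@H]3CC(C)=CC[C@@H]13 | intermediate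
10 | 3α,4α-epoxide of 9 | CC[Si](CC)(CC)O[C@@]1(COCc2ccc(OC)cc2)C=CC(OC)(OC)[C@H]3C[C@]4(C)O[C@@H]4C[C@@H]13 | intermediate
11 | 3β-phenylselanyl-4α-ol | CC[Si](CC)(CC)O[C@@]1(COCc2ccc(OC)cc2)C=CC(OC)(OC)[C@H]3C[C@](C)(O)[C@@H]([Se]c4ccccc4)C[C@@H]13 | intermediate
12 | selenoxide of 11 | CC[Si](CC)(CC)O[C@@]1(COCc2ccc(OC)cc2)C=CC(OC)(OC)[C@H]3C[C@](C)(O)[C@@H]([Se](=O)c4ccccc4)C[C@@H]13 | intermediate
13 | 4α-hydroxy-2-ene, C7 dimethyl ketal | CC[Si](CC)(CC)O[C@@]1(COCc2ccc(OC)cc2)C=CC(OC)(OC)[C@H]3C[C@](C)(O)C=C[C@@H]13 | intermediate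
14 | C7 enone | CC[Si](CC)(CC)O[C@@]1(COCc2ccc(OC)cc2)C=CC(=O)[C@H]3C[C@](C)(O)C=C[C@@H]13 | intermediate
15 | 8α,9α-epoxy ketone | CC[Si](CC)(CC)O[C@@]1(COCc2ccc(OC)cc2)[C@@H]4O[C@@H]4C(=O)[C@H]3C[C@](C)(O)C=C[C@@H]13 | intermediate
16 | desilylated 10β-hydroxy-8α,9α-epoxy ketone | O[C@@]1(COCc2ccc(OC)cc2)[C@@H]4O[C@@H]4C(=O)[C@H]3C[C@](C)(O)C=C[C@@H]13 | intermediate
17 | rearranged 8α-hydroxy-9β,10β-epoxy ketone | [C@@]14(COCc2ccc(OC)cc2)O[C@H]4[C@H](O)C(=O)[C@H]3C[C@](C)(O)C=C[C@@H]13 | intermediate
18 | 8α-(4-methoxybenzyloxy)-9β,10β-epoxy ketone, 4α-ol | [C@@]14(COCc2ccc(OC)cc2)O[C@H]4[C@H](OCc2ccc(OC)cc2)C(=O)[C@H]3C[C@](C)(O)C=C[C@@H]13 | intermediate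
19 | 4-O-tert-butyldimethylsilyl ether of 18 | [C@@]14(COCc2ccc(OC)cc2)O[C@H]4[C@H](OCc2ccc(OC)cc2)C(=O)[C@H]3C[C@](C)(O[Si](C)(C)C(C)(C)C)C=C[C@@H]13 | intermediate
20 | 6α-hydroxy ketone | [C@@]14(COCc2ccc(OC)cc2)O[C@H]4[C@H](OCc2ccc(OC)cc2)C(=O)[C@@]3(O)C[C@](C)(O[Si](C)(C)C(C)(C)C)C=C[C@@H]13 | intermediate
21 | 3-(tert-butyldimethylsilyloxy)propanoic acid | OC(=O)CCO[Si](C)(C)C(C)(C)C | starting material
22 | 6-O-[3-(tert-butyldimethylsilyloxy)propanoyl] ester | [C@@]14(COCc2ccc(OC)cc2)O[C@H]4[C@H](OCc2ccc(OC)cc2)C(=O)[C@@]3(OC(=O)CCO[Si](C)(C)C(C)(C)C)C[C@](C)(O[Si](C)(C)C(C)(C)C)C=C[C@@H]13 | intermediate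
23 | aldol lactone (mixture at C7 and C11) | [C@@]14(COCc2ccc(OC)cc2)O[C@H]4[C@H](OCc2ccc(OC)cc2)C5(O)C(CO[Si](C)(C)C(C)(C)C)C(=O)O[C@@]53C[C@](C)(O[Si](C)(C)C(C)(C)C)C=C[C@@H]13 | intermediate
24 | tricyclic butenolide | [C@@]14(COCc2ccc(OC)cc2)O[C@H]4[C@H](OCc2ccc(OC)cc2)C5=C(CO[Si](C)(C)C(C)(C)C)C(=O)O[C@@]53C[C@](C)(O[Si](C)(C)C(C)(C)C)C=C[C@@H]13 | intermediate
25 | ring-opened (Z)-hydroxy carboxylate, potassium salt | [C@@]14(COCc2ccc(OC)cc2)O[C@H]4[C@H](OCc2ccc(OC)cc2)/C(=C(\CO[Si](C)(C)C(C)(C)C)C(=O)[O-])[C@@]3(O)C[C@](C)(O[Si](C)(C)C(C)(C)C)C=C[C@@H]13.[K+] | intermediate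
26 | ten-membered hydroxybutenolide (both C6 epimers) | COc1ccc(CO[C@@H]2C3=C(CO[Si](C)(C)C(C)(C)C)C(=O)OC3(O)C[C@](C)(O[Si](C)(C)C(C)(C)C)/C=C\C=C(\COCc3ccc(OC)cc3)[C@H]2O)cc1 | intermediate
27 | dienol lactone 9-acetate | COc1ccc(CO[C@@H]2C3=C(CO[Si](C)(C)C(C)(C)C)C(=O)O/C3=C/[C@](C)(O[Si](C)(C)C(C)(C)C)/C=C\C=C(\COCc3ccc(OC)cc3)[C@H]2OC(C)=O)cc1 | intermediate
28 | 4,13-diol | COc1ccc(CO[C@@H]2C3=C(CO)C(=O)O/C3=C/[C@](C)(O)/C=C\C=C(\COCc3ccc(OC)cc3)[C@H]2OC(C)=O)cc1 | intermediate
29 | 13-acetate | COc1ccc(CO[C@@H]2C3=C(COC(C)=O)C(=O)O/C3=C/[C@](C)(O)/C=C\C=C(\COCc3ccc(OC)cc3)[C@H]2OC(C)=O)cc1 | intermediate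
30 | 2,3-epoxide | COc1ccc(CO[C@@H]2C3=C(COC(C)=O)C(=O)O/C3=C/[C@](C)(O)[C@@H]3O[C@@H]3/C=C(/COCc3ccc(OC)cc3)[C@H]2OC(C)=O)cc1 | intermediate
31 | 8,14-diol | O[C@@H]1C2=C(COC(C)=O)C(=O)O/C2=C/[C@](C)(O)[C@@H]2O[C@@H]2/C=C(/CO)[C@H]1OC(C)=O | intermediate
32 | ethyl (E)-3-methyl-4-oxobut-2-enoate | CCOC(=O)/C=C(\C)C=O | starting material
33 | ethyl (E)-4-hydroxy-3-methylbut-2-enoate | CCOC(=O)/C=C(\C)CO | intermediate
34 | ethyl (E)-4-(tert-butyldimethylsilyloxy)-3-methylbut-2-enoate | CCOC(=O)/C=C(\C)CO[Si](C)(C)C(C)(C)C | intermediate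
35 | (E)-4-(tert-butyldimethylsilyloxy)-3-methylbut-2-enoic acid | OC(=O)/C=C(\C)CO[Si](C)(C)C(C)(C)C | intermediate
36 | 14-ester with free 8-OH | O[C@@H]1C2=C(COC(C)=O)C(=O)O/C2=C/[C@](C)(O)[C@@H]2O[C@@H]2/C=C(/COC(=O)/C=C(\C)CO[Si](C)(C)C(C)(C)C)[C@H]1OC(C)=O | intermediate
37 | angelic acid | C/C=C(/C)C(=O)O | starting material
38 | angelic 2,4,6-trichlorobenzoic anhydride | C/C=C(/C)C(=O)OC(=O)c1c(Cl)cc(Cl)cc1Cl | intermediate
39 | silyl-protected target | C/C=C(/C)C(=O)O[C@@H]1C2=C(COC(C)=O)C(=O)O/C2=C/[C@](C)(O)[C@@H]2O[C@@H]2/C=C(/COC(=O)/C=C(\C)CO[Si](C)(C)C(C)(C)C)[C@H]1OC(C)=O | intermediate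
40 | CNP0290534.1 | C/C=C(/C)C(=O)O[C@@H]1C2=C(COC(C)=O)C(=O)O/C2=C/[C@](C)(O)[C@@H]2O[C@@H]2/C=C(/COC(=O)/C=C(\C)CO)[C@H]1OC(C)=O | target

## Step count and least certain steps

Total step count: 25. Longest linear sequence: 21 steps (steps 1, 3 to 19, 23 to 25).

Step 14 (key step). Most likely failure: saponification occurs but the fragmentation is slow, because an epoxide is a weak nucleofuge without electrophilic assistance. The butenolide or its carboxylate could then undergo vinylogous deprotonation at C8 with β-elimination of the epoxide, which destroys the leaving group. Fallback, from 24 to 26: reduce the lactone with i-Bu2AlH (CH2Cl2, −78 °C) to the lactol F1. Its ring-opened hydroxy enal form binds Ti(OiPr)4 (toluene, 60 °C) as a tertiary C6 titanium alkoxide, and the tetravalent titanium also activates the epoxide oxygen; this is the Lewis-acid form of the epoxy-alcohol fragmentation and should give the keto enal F2. Oxidation of the aldehyde with NaClO2/NaH2PO4/2-methylbut-2-ene should then give the keto acid, which closes to 26.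

Step 10. Most likely failure: enolisation toward C8 instead of C6, followed by β-elimination of the C9–C10 epoxide, which removes the nucleofuge needed in step 14. Fallback, from 15 to 22: run the fluoride step without the bromide so that the rearranged hydroxy ketone 17 is isolated. With 3.3 equiv LiN(SiMe3)2 the C8 and C4 hydroxyls become alkoxides first; the C8 alkoxide forbids enolisation toward C8, and oxaziridine oxidation should give the 4,6,8-triol F3. Ag2O and 4-methoxybenzyl bromide etherify the only secondary hydroxyl to the 8-O-(4-methoxybenzyl) ether F4. Esterification with 21 (EDC, DMAP) at the activated α-ketol hydroxyl gives the ester F5, and silylation of the remaining tertiary C4 hydroxyl (TBSOTf, 2,6-lutidine) returns to 22.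

Step 12. Most likely failure: competing deprotonation of the ketone at C8 (with epoxide elimination) or retro-aldol cleavage on warming, because a strong amide base is used beside an enolisable ketone. Fallback, from 20 to 24: acylate 20 with 2-(diethoxyphosphoryl)acrylic acid (EDC, DMAP) to the phosphonoacrylate ester F6. KOSiMe2tBu in THF adds to the vinylphosphonate (oxa-Michael), and the phosphonate anion formed olefinates the C7 ketone in an intramolecular Horner–Wadsworth–Emmons reaction, which should give 24 directly under weakly basic conditions.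

Step 15. Most likely failure: acetylation of the hemiketal hydroxyl to a stable pseudo-acetate without elimination, or enol acylation through the other enol geometry so that C5=C6 forms with C4 trans to C7. Fallback, from 26 to 27: acetylate only the C9 hydroxyl (AcCl, 2,4,6-collidine, −40 °C) to the 9-acetate F7, then dehydrate the hemiketal with methyl N-(triethylammoniosulfonyl)carbamate (benzene, 50 °C). The syn-elimination of the sulfamate from the cyclic form removes a C5 hydrogen within the lactone framework and should give 27.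

## Further compounds

F1 | step 14 | lactol from 24 (C12 hemiacetal) | [C@@]14(COCc2ccc(OC)cc2)O[C@H]4[C@H](OCc2ccc(OC)cc2)C5=C(CO[Si](C)(C)C(C)(C)C)C(O)O[C@@]53C[C@](C)(O[Si](C)(C)C(C)(C)C)C=C[C@@H]13
F2 | step 14 | ten-membered (Z)-keto enal with free 9-OH | COc1ccc(CO[C@@H]2/C(=C(\CO[Si](C)(C)C(C)(C)C)C=O)C(=O)C[C@](C)(O[Si](C)(C)C(C)(C)C)/C=C\C=C(\COCc3ccc(OC)cc3)[C@H]2O)cc1
F3 | step 10 | 4α,6α,8α-triol 9β,10β-epoxy ketone | [C@@]14(COCc2ccc(OC)cc2)O[C@H]4[C@H](O)C(=O)[C@@]3(O)C[C@](C)(O)C=C[C@@H]13
F4 | step 10 | 8-O-(4-methoxybenzyl) ether of F3 | [C@@]14(COCc2ccc(OC)cc2)O[C@H]4[C@H](OCc2ccc(OC)cc2)C(=O)[C@@]3(O)C[C@](C)(O)C=C[C@@H]13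
F5 | step 10 | 6-O-[3-(tert-butyldimethylsilyloxy)propanoyl] ester of F4 | [C@@]14(COCc2ccc(OC)cc2)O[C@H]4[C@H](OCc2ccc(OC)cc2)C(=O)[C@@]3(OC(=O)CCO[Si](C)(C)C(C)(C)C)C[C@](C)(O)C=C[C@@H]13
F6 | step 12 | 6-O-[2-(diethoxyphosphoryl)acryloyl] ester of 20 | [C@@]14(COCc2ccc(OC)cc2)O[C@H]4[C@H](OCc2ccc(OC)cc2)C(=O)[C@@]3(OC(=O)C(=C)P(=O)(OCC)OCC)C[C@](C)(O[Si](C)(C)C(C)(C)C)C=C[C@@H]13
F7 | step 15 | 9-acetate of hydroxybutenolide 26 | COc1ccc(CO[C@@H]2C3=C(CO[Si](C)(C)C(C)(C)C)C(=O)OC3(O)C[C@](C)(O[Si](C)(C)C(C)(C)C)/C=C\C=C(\COCc3ccc(OC)cc3)[C@H]2OC(C)=O)cc1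
A1 | alternative 1 | seco (Z)-alkenyl iodide C9 aldehyde | CC(C)(C)[Si](C)(C)O[C@@H](C=O)C1=C(COC(C)=O)C(=O)O/C1=C/[C@](C)(O[Si](CC)(CC)CC)[C@@H]2O[C@@H]2/C=C(\I)COCc3ccc(OC)cc3
A2 | alternative 2 | 1,2-dialkenylcyclohex-3-en-1-ol with two enol ether termini | C[C@@]1(O[Si](CC)(CC)CC)C=C[C@@H](/C(CO[Si](C)(C)C(C)(C)C)=C/OCOC)[C@](O)(/C(=C/OCc2ccc(OC)cc2)C(CO[Si](C)(C)C(C)(C)C)C(=O)OC)C1
A3 | alternative 3 | 2-silyloxyfuran C5 aldehyde | O=C[C@](C)(O[Si](CC)(CC)CC)[C@@H]1O[C@@H]1/C=C(/COCc1ccc(OC)cc1)[C@@H](OC(C)=O)[C@H](O[Si](C)(C)C(C)(C)C)c1c(COC(C)=O)c(O[Si](C(C)C)(C(C)C)C(C)C)oc1
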